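The runs stem from a simulated flask on assumed constants, noise included.

If the left-handed substrate must shrink against a right-handed substrate that barely moves (it reads 49.1 % at the end of the south run), we count halvings: an excess of 90 % needs 4.25 halvings of the left-to-right ratio.

| flask | left-handed substrate | right-handed substrate | partner | precatalyst | remark | time |
|---|---|---|---|---|---|---|
| south | 0.067 M | 0.067 M | 0.55 equiv | 5 mol% | run made earlier |  |
| south-west | 0.067 M | 0.067 M | 2.2 equiv | 5 mol% | run made earlier |  |
| flask | 0.067 M | 0.067 M | 1.10 equiv | 5 mol% |  | 2.5 min |

| run | time / s | right-handed substrate / % | left-handed substrate / % | left-handed product / % |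
|---|---|---|---|---|
| south | 10.0 | 49.8 | 45.7 | 3.7 |
| south | 20.0 | 49.9 | 38.8 | 10.2 |
| south | 50.0 | 49.4 | 26.4 | 22.2 |
| south | 120 | 49.1 | 23.3 | 25.3 |
| south-west | 30.0 | 47.0 | 0.7 | 49.0 |
| south-west | 60.0 | 44.3 | 0.4 | 50.4 |
| south-west | 90.0 | 41.6 | 0.5 | 49.8 |
| south-west | 120 | 39.0 | 0 | 49.6 |

(scatter of a reading: 0.3 percentage points)

- whether the excess of right-handed substrate over left-handed substrate among what is left of the two reaches 90 % by 2.5 min (no / yes)
- the highest excess of right-handed substrate over left-handed substrate among what is left of the two up to 2.5 min

Now the rate. In the south run, we take the gap between the left-handed substrate and its last reading as a stand-in for the partner remaining, and it shrinks from 15 percentage points to 3.1 points of the charge between 20.0 s and 50.0 s. So we read the south rate as proportional to partner, with a half-life of the gap read as 12.9 s. With twice the partner of the south run, the flask on that reading starts at the doubled rate, start-up apart. Falling partner is the slowing we count, and on this count the wanted excess comes with the rate cut 7.21-fold and the left-to-right ratio down 19.0-fold. Because the rate falls less than the left-handed substrate does, its half-life stays within 12.9 s on our count, and the halvings need about 54.8 s plus start-up. The 2.5 min allowed hold 11.6 such half-lives, more than the count needs, so we commit to yes, with a top above the forecast's. The south-west run, with 2.2 equiv of partner, reads 6.07 halvings by 30.0 s, a reading that rests on 0.7 % of left-handed substrate against a scatter of 0.3 points.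

The forecast says yes, with a top of 93 % (range 89 % to 96.5 %): “Reaching 90% is likely, but it is close.”

The flask gives yes, with a top of 98.3 %.

    free catalyst + left-handed substrate ⇌ catalyst intermediate A (K = 120 L mol⁻¹, k = 130 L mol⁻¹ s⁻¹)
    free catalyst + right-handed substrate ⇌ catalyst intermediate B (K = 4.20 L mol⁻¹, k = 240 L mol⁻¹ s⁻¹)
    partner + catalyst intermediate A → free catalyst + left-handed product (k = 29.0 L mol⁻¹ s⁻¹)
    partner + catalyst intermediate B → free catalyst + right-handed product (k = 2.80 L mol⁻¹ s⁻¹)
    partner + precatalyst → free catalyst + spent reagent (k = 1.30 L mol⁻¹ s⁻¹)

The flask passes 90 % at 69.2 s, so its 4.25 halvings took 16.3 s each on average, start-up included, and the 2.60 further halvings up to 2.5 min took 31.1 s each, slower than the first ones. In the flask, the forward rate of binding of free catalyst to left-handed substrate, taken against its forward rate of binding to right-handed substrate, fell from 0.28 at 0.313 min to 0.0047 at 2.50 min.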